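**Retrosynthetic overview**

1. Each C15 half is numbered as in squalene: C2 = CMe2, C3, C6 = quaternary C–Me, C7 = ring-fusion CH–O, C10, C11, C12 = bridge CH2. Primes mark the keto-carbinol ("eastern") half. Both halves have the same absolute configuration, so both come from one acyclic (3S,6S,7S)-diepoxy allylsilane ester 8 (geranyl bromide + methyl acetoacetate, 4 steps).
2. Enabling feature: in the hydroxy-oxepane the ring O joins C7 to C2. C2 is flanked by the C3 carbinol and C7 by the quaternary C6, and C6 is bonded to C11 next to the C10 exocyclic methylene. This is the imprint of a 2,3;6,7-diepoxide opened twice in the endo sense and terminated by a C10=C11 allylsilane.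
3. Last disconnection (key step): O–C2 and C6–C11 of the western bicycle are cut together. This leaves an acyclic diepoxy allylsilane chain on the finished eastern bicycle (25).
4. C12–C12′ is cut next: lithiated eastern sulfone 18 + western allylic bromide 21. In the forward sense the sulfone is then removed and C3′ is oxidised.
5. Ring order: eastern oxepane + cyclohexane first (the same cascade on 8, then C10′=CH2 → C=O → axial carbinol). Western oxepane + cyclohexane come last.

Key step: step 16

Assumption: the L-fructose-derived Shi ketone (the enantiomer of the commercial D-fructose-derived catalyst, also accessible from L-sorbose) is treated as a purchasable catalyst, and its preparation is not counted.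

Remark: C12′ of 23, the spiro carbon of 13 and the sulfur of 17 are formed without control. All three centres disappear in the same or the next step.

**Step 1**
Reactants: 1 geranyl bromide; 2 methyl acetoacetate
Product: 4 methyl (6E)-7,11-dimethyl-3-oxododeca-6,10-dienoate, via sodium lithium dianion of methyl acetoacetate 3 (not isolated)
Conditions: 2, NaH, THF, 0 °C; n-BuLi, 0 °C; then 1, 0 °C to rt; cold dil. HCl quench
Reagents that add atoms: none
Why: γ-Alkylation of an acetoacetate dianion: the more basic terminal carbanion of 3 displaces the primary allylic bromide by SN2, which forms C8–C9 and leaves the E-alkene of the geranyl unit untouched.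

**Step 2**
Reactants: 4 β-keto ester
Product: 6 methyl (2Z,6E)-3-(diethoxyphosphoryloxy)-7,11-dimethyldodeca-2,6,10-trienoate, via chelated sodium Z-enolate 5 (not isolated)
Conditions: NaH, Et2O, 0 °C; ClP(O)(OEt)2, 0 °C to rt
Reagents that add atoms: diethyl chlorophosphate CCOP(=O)(Cl)OCC
Why: O-Phosphorylation of a β-keto ester enolate: in ether the sodium ion chelates both oxygens of 5, so the phosphate ends up cis to the ester (Z) and the chain trans to it.

**Step 3**
Reactants: 6 Z-enol phosphate
Product: 7 methyl (2Z,6E)-7,11-dimethyl-3-[(trimethylsilyl)methyl]dodeca-2,6,10-trienoate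
Conditions: Me3SiCH2MgCl, Ni(acac)2 (cat.), THF, 0 °C to rt; cold dil. HCl quench
Reagents that add atoms: (trimethylsilyl)methylmagnesium chloride C[Si](C)(C)C[Mg]Cl
Why: Nickel-catalysed Kumada coupling of an enol phosphate runs with retention of alkene geometry, so CH2SiMe3 takes the place cis to the ester and C12 stays trans to C9, as the chair cyclisations require.

**Step 4**
Reactants: 7 triene allylsilane ester
Product: 8 methyl (2Z,6S,7S,10S)-6,7:10,11-diepoxy-7,11-dimethyl-3-[(trimethylsilyl)methyl]dodec-2-enoate (= 3S,6S,7S in squalene numbering)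
Conditions: L-fructose-derived Shi ketone (cat.), Oxone, K2CO3, Na2B4O7/Na2EDTA buffer (pH 10.5), Bu4NHSO4, MeCN–DMM–H2O, 0 °C
Reagents that add atoms: Oxone (potassium peroxymonosulfate) [K+].[O-]S(=O)(=O)OO
Why: Shi asymmetric epoxidation: the chiral dioxirane attacks the two electron-rich trisubstituted alkenes through the spiro transition state on the face opposite to that used by the D-fructose catalyst (which gives R,R) and so sets 3S,6S,7S, while the ester-conjugated C10=C11 bond is too electron-poor to be oxidised.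

**Step 5**
Reactants: 8 diepoxy allylsilane ester
Product: 10 methyl (3S,5aS,6R,9aS)-2,2,5a-trimethyl-7-methylidene-3-(trimethylsilyloxy)decahydro-1-benzoxepine-6-carboxylate, via bicyclic epoxonium triflate 9 (not isolated)
Conditions: TMSOTf, 2,6-di-tert-butyl-4-methylpyridine (DTBMP), CH2Cl2 (dilute), −78 °C; Et3N, aq. NaHCO3
Reagents that add atoms: trimethylsilyl trifluoromethanesulfonate C[Si](C)(C)OS(=O)(=O)C(F)(F)F
Why: Silyl-triflate-promoted tandem oxa-/carbacyclisation of a 1,5-diepoxide with Hosomi–Sakurai-type allylsilane termination (mechanism as in step 16): C3′ and C7′ keep their epoxide configuration, C6′ is inverted to give the trans ring fusion, and the chair transition state with the Z-allylsilane places the ester equatorial at C11′.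

**Step 6**
Reactants: 10 bicyclic silyl ether ester
Product: 12 (3S,5aS,6R,9aS)-6-(hydroxymethyl)-2,2,5a-trimethyl-7-methylidenedecahydro-1-benzoxepin-3-ol, via silyl ether alcohol 11 (not isolated)
Conditions: LiAlH4, THF, 0 °C to rt; cold 1 M HCl work-up
Reagents that add atoms: none
Why: Hydride reduction of the hindered equatorial ester to the primary alcohol touches no stereocentre, and the acidic work-up hydrolyses the labile trimethylsilyl ether of 11.

**Step 7**
Reactants: 12 methylidene diol
Product: 14 (3S,5aS,6R,9aS)-3-hydroxy-6-(hydroxymethyl)-2,2,5a-trimethyloctahydro-1-benzoxepin-7(2H)-one, via secondary ozonide 13 (not isolated)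
Conditions: O3, CH2Cl2, −78 °C; Me2S, −78 °C to rt
Reagents that add atoms: ozone [O-][O+]=O
Why: Ozonolysis with reductive work-up cleaves the only alkene to the C10′ ketone, and C11′ keeps its thermodynamically preferred equatorial substituent.

**Step 8**
Reactants: 14 keto diol
Product: 15 (3S,5aS,6R,7R,9aS)-6-(hydroxymethyl)-2,2,5a,7-tetramethyldecahydro-1-benzoxepine-3,7-diol
Conditions: MeLi, anhydrous CeCl3 (excess), THF, −78 °C; aq. NH4Cl
Reagents that add atoms: methyllithium [Li]C (delivered as methylcerium dichloride)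
Why: Organocerium (Imamoto) 1,2-addition is nucleophilic but barely basic, which suppresses enolisation and retro-aldol loss of the hydroxymethyl group, and the axial C6′ methyl group blocks the axial trajectory so that methyl enters equatorially and the new C10′ hydroxyl is axial (10′R).

**Step 9**
Reactants: 15 triol
Product: 16 (3S,5aS,6S,7R,9aS)-2,2,5a,7-tetramethyl-6-[(phenylsulfanyl)methyl]decahydro-1-benzoxepine-3,7-diol
Conditions: PhSSPh, n-Bu3P, THF, rt to 50 °C
Reagents that add atoms: diphenyl disulfide c1ccc(cc1)SSc1ccccc1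
Why: The Hata reaction (Mitsunobu-type SN2 displacement through the alkoxyphosphonium salt) is selective for the primary hydroxyl over the neopentyl-type secondary and the tertiary one.

**Step 10**
Reactants: 16 sulfide
Product: 18 (3S,5aS,6S,7R,9aS)-2,2,5a,7-tetramethyl-6-[(phenylsulfonyl)methyl]decahydro-1-benzoxepine-3,7-diol, via sulfoxide 17 (not isolated)
Conditions: mCPBA (2.2 equiv), NaHCO3, CH2Cl2, 0 °C
Reagents that add atoms: 3-chloroperbenzoic acid OOC(=O)c1cccc(Cl)c1
Why: Peracid oxidation of the sulfide through sulfoxide 17 to the sulfone meets no alkene or other oxidisable group in this fragment.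

**Step 11**
Reactants: 8 diepoxy allylsilane ester
Product: 19 (2Z,6S,7S,10S)-6,7:10,11-diepoxy-7,11-dimethyl-3-[(trimethylsilyl)methyl]dodec-2-en-1-ol
Conditions: DIBAL-H (2.2 equiv), CH2Cl2, −78 °C; Rochelle salt
Reagents that add atoms: none
Why: DIBAL-H 1,2-reduction of the enoate at low temperature gives the allylic alcohol without opening the trisubstituted epoxides or changing the alkene geometry.

**Step 12**
Reactants: 19 allylic alcohol
Product: 21 (2Z,6S,7S,10S)-1-bromo-6,7:10,11-diepoxy-7,11-dimethyl-3-[(trimethylsilyl)methyl]dodec-2-ene, via allylic mesylate 20 (not isolated)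
Conditions: MsCl, Et3N, CH2Cl2, −40 °C; LiBr, THF, 0 °C; used at once
Reagents that add atoms: lithium bromide [Li+].[Br-]; methanesulfonyl chloride CS(=O)(=O)Cl (its atoms stay only in 20)
Why: Mesylation followed by SN2 displacement with bromide under non-acidic conditions is the standard access to epoxide-bearing allylic bromides and keeps the Z-alkene; 21 is not stored because the Si–C–C=C–C–Br array can undergo 1,4-elimination.

**Step 13**
Reactants: 18 eastern sulfone; 21 western allylic bromide
Product: 23 C12′-phenylsulfonyl coupling product (western diepoxy allylsilane chain on the eastern bicyclic diol; C12′ epimers), via trilithiated sulfone 22 (not isolated)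
Conditions: 18, n-BuLi (3.05 equiv), THF–DMPU, −78 to −30 °C; then 21, −78 °C; water quench
Reagents that add atoms: none
Why: Alkylation of an α-sulfonyl carbanion: in 22 the carbanion is by far the most reactive site and attacks the unhindered primary allylic bromide by SN2 at −78 °C, much faster than lithium alkoxides or trisubstituted epoxides can react, which forms C12–C12′.

**Step 14**
Reactants: 23 coupled sulfone
Product: 24 (10Z)-diepoxy allylsilane diol (C3′–OH and C10′–OH free; C12′ now CH2)
Conditions: Na(Hg), Na2HPO4, MeOH–THF, −20 to 0 °C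
Reagents that add atoms: none
Why: Reductive desulfonylation with buffered sodium amalgam (single-electron C–S cleavage, then protonation) removes the auxiliary group and the C12′ stereocentre without touching epoxides, allylsilane or alcohols.

**Step 15**
Reactants: 24 diol
Product: 25 cascade precursor: (3S,6S,7S,10Z)-diepoxy allylsilane chain on the eastern oxepan-3′-one bearing the free C10′ carbinol
Conditions: Dess–Martin periodinane, NaHCO3, CH2Cl2, 0 °C to rt
Reagents that add atoms: none
Why: Dess–Martin oxidation under bicarbonate buffer converts the only secondary alcohol into the C3′ ketone, while the tertiary carbinol, the epoxides and the allylsilane are inert.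

**Step 16**
Reactants: 25 cascade precursor
Product: 28 bis(trimethylsilyl) ether of the target (C3–OSiMe3 and C10′–OSiMe3), via O-silylated cascade precursor 26 (not isolated), via bicyclic epoxonium triflate 27 (not isolated)
Conditions: TMSOTf (3 equiv), DTBMP (4 equiv), CH2Cl2 (high dilution), −78 °C; Et3N, aq. NaHCO3
Reagents that add atoms: trimethylsilyl trifluoromethanesulfonate C[Si](C)(C)OS(=O)(=O)C(F)(F)F
Why: After in situ silylation of the C10′ carbinol (26), TMSOTf silylates the terminal 2,3-epoxide, whose C2–O bond is loosened because C2 is tertiary, and the oxygen of the 6,7-epoxide attacks C2 to give the 1-oxoniabicyclo[4.1.0]heptane ion 27, the event that forms the O–C2 bond of the oxepane. The C10=C11 allylsilane then attacks C6, the methyl-bearing carbon of the epoxonium ion, anti to the breaking C6–O bond through a chair transition state, and the β-silyl cation at C10 loses Me3Si+ to triflate, which fixes the alkene as the exocyclic methylene. The closest known reaction type is the silyl-triflate-promoted tandem oxa-/carbacyclisation of 1,5-diepoxides terminated by allyl-, propargyl- or enol silanes, an extension of the epoxide-initiated, allylsilane-terminated polyene cyclisation. Ring closures: a 6-endo-tet attack at C2 gives 27, which becomes the seven-membered ring when C6–O breaks (net 7-endo-tet opening of the 2,3-epoxide), and the cyclohexane closes 6-endo-tet at C6 and 6-endo-trig at the alkene. Stereocontrol: C3 and C7 keep their C–O bonds and hence the S configurations set in step 4, C6 is inverted stereospecifically (trans fusion, axial methyl), and C11 (R) is set by the chair folding together with the Z-allylsilane geometry, which puts the C12 chain equatorial. The step needs endo over exo opening at both epoxides, secured by the gem-dimethyl group at C2 and the methyl group at C6 (attack at the carbon that best carries positive charge), and clean termination, secured by silicon and by DTBMP, which traps the triflic acid released on silylation of the carbinol.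

**Step 17**
Reactants: 28 bis(trimethylsilyl) ether
Product: 29 target CNP0160418.1
Conditions: HF·pyridine, pyridine–THF, 0 °C
Reagents that add atoms: none
Why: Fluoride-mediated cleavage of both trimethylsilyl ethers under pyridine-buffered conditions leaves the exocyclic alkene, the ketone and the tertiary alcohol unchanged.

**Compound list**

1 | geranyl bromide, (2E)-1-bromo-3,7-dimethylocta-2,6-diene | CC(C)=CCC/C(C)=C/CBr | starting material
2 | methyl acetoacetate | CC(=O)CC(=O)OC | starting material
3 | sodium lithium dianion of methyl acetoacetate | [Na+].[Li+].C=C([O-])C=C([O-])OC | intermediate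
4 | methyl (6E)-7,11-dimethyl-3-oxododeca-6,10-dienoate | CC(C)=CCC/C(C)=C/CCC(=O)CC(=O)OC | intermediate
5 | chelated sodium Z-enolate of 4 | [Na+].CC(C)=CCC/C(C)=C/CC/C([O-])=C/C(=O)OC | intermediate
6 | methyl (2Z,6E)-3-(diethoxyphosphoryloxy)-7,11-dimethyldodeca-2,6,10-trienoate | CC(C)=CCC/C(C)=C/CC/C(OP(=O)(OCC)OCC)=C/C(=O)OC | intermediate
7 | methyl (2Z,6E)-7,11-dimethyl-3-[(trimethylsilyl)methyl]dodeca-2,6,10-trienoate | CC(C)=CCC/C(C)=C/CC/C(C[Si](C)(C)C)=C/C(=O)OC | intermediate
8 | methyl (2Z,6S,7S,10S)-6,7:10,11-diepoxy-7,11-dimethyl-3-[(trimethylsilyl)methyl]dodec-2-enoate | CC1(C)O[C@H]1CC[C@]2(C)O[C@H]2CC/C(C[Si](C)(C)C)=C/C(=O)OC | intermediate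
9 | bicyclic epoxonium triflate from 8 (O bonded to C2′, C6′ and C7′; C3′–OSiMe3) | CC1(C)[C@@H](O[Si](C)(C)C)CC[C@@]2(C)[C@H](CC/C(C[Si](C)(C)C)=C/C(=O)OC)[O+]12.[O-]S(=O)(=O)C(F)(F)F | intermediate
10 | methyl (3S,5aS,6R,9aS)-2,2,5a-trimethyl-7-methylidene-3-(trimethylsilyloxy)decahydro-1-benzoxepine-6-carboxylate | C=C1CC[C@@H]2OC(C)(C)[C@@H](O[Si](C)(C)C)CC[C@@]2(C)[C@@H]1C(=O)OC | intermediate
11 | primary alcohol from 10 with the C3′ trimethylsilyl ether still in place | C=C1CC[C@@H]2OC(C)(C)[C@@H](O[Si](C)(C)C)CC[C@@]2(C)[C@@H]1CO | intermediate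
12 | (3S,5aS,6R,9aS)-6-(hydroxymethyl)-2,2,5a-trimethyl-7-methylidenedecahydro-1-benzoxepin-3-ol | C=C1CC[C@@H]2OC(C)(C)[C@@H](O)CC[C@@]2(C)[C@@H]1CO | intermediate
13 | secondary ozonide (spiro-1,2,4-trioxolane at C10′) of 12 | C1OOC2(O1)CC[C@@H]3OC(C)(C)[C@@H](O)CC[C@@]3(C)[C@@H]2CO | intermediate
14 | (3S,5aS,6R,9aS)-3-hydroxy-6-(hydroxymethyl)-2,2,5a-trimethyloctahydro-1-benzoxepin-7(2H)-one | O=C1CC[C@@H]2OC(C)(C)[C@@H](O)CC[C@@]2(C)[C@@H]1CO | intermediate
15 | (3S,5aS,6R,7R,9aS)-6-(hydroxymethyl)-2,2,5a,7-tetramethyldecahydro-1-benzoxepine-3,7-diol (axial C10′–OH) | C[C@@]1(O)CC[C@@H]2OC(C)(C)[C@@H](O)CC[C@@]2(C)[C@@H]1CO | intermediate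
16 | (3S,5aS,6S,7R,9aS)-2,2,5a,7-tetramethyl-6-[(phenylsulfanyl)methyl]decahydro-1-benzoxepine-3,7-diol | C[C@@]1(O)CC[C@@H]2OC(C)(C)[C@@H](O)CC[C@@]2(C)[C@@H]1CSc3ccccc3 | intermediate
17 | sulfoxide of 16 (sulfur epimers) | C[C@@]1(O)CC[C@@H]2OC(C)(C)[C@@H](O)CC[C@@]2(C)[C@@H]1CS(=O)c3ccccc3 | intermediate
18 | (3S,5aS,6S,7R,9aS)-2,2,5a,7-tetramethyl-6-[(phenylsulfonyl)methyl]decahydro-1-benzoxepine-3,7-diol | C[C@@]1(O)CC[C@@H]2OC(C)(C)[C@@H](O)CC[C@@]2(C)[C@@H]1CS(=O)(=O)c3ccccc3 | intermediate
19 | (2Z,6S,7S,10S)-6,7:10,11-diepoxy-7,11-dimethyl-3-[(trimethylsilyl)methyl]dodec-2-en-1-ol | CC1(C)O[C@H]1CC[C@]2(C)O[C@H]2CC/C(C[Si](C)(C)C)=C/CO | intermediate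
20 | methanesulfonate of 19 | CC1(C)O[C@H]1CC[C@]2(C)O[C@H]2CC/C(C[Si](C)(C)C)=C/COS(C)(=O)=O | intermediate
21 | (2Z,6S,7S,10S)-1-bromo-6,7:10,11-diepoxy-7,11-dimethyl-3-[(trimethylsilyl)methyl]dodec-2-ene | CC1(C)O[C@H]1CC[C@]2(C)O[C@H]2CC/C(C[Si](C)(C)C)=C/CBr | intermediate
22 | trilithiated 18 (two alkoxides, α-sulfonyl carbanion at C12′) | [Li+].[Li+].[Li+].C[C@@]1([O-])CC[C@@H]2OC(C)(C)[C@@H]([O-])CC[C@@]2(C)[C@@H]1[CH-]S(=O)(=O)c3ccccc3 | intermediate
23 | C12′-phenylsulfonyl coupling product (C12′ epimers) | CC1(C)O[C@H]1CC[C@]2(C)O[C@H]2CC/C(C[Si](C)(C)C)=C/CC([C@H]3[C@]4(C)CC[C@H](O)C(C)(C)O[C@H]4CC[C@@]3(C)O)S(=O)(=O)c5ccccc5 | intermediate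
24 | desulfonylated (3S,6S,7S,10Z)-diepoxy allylsilane diol | CC1(C)O[C@H]1CC[C@]2(C)O[C@H]2CC/C(C[Si](C)(C)C)=C/CC[C@H]3[C@]4(C)CC[C@H](O)C(C)(C)O[C@H]4CC[C@@]3(C)O | intermediate
25 | cascade precursor (C3′ ketone, free C10′ carbinol) | CC1(C)O[C@H]1CC[C@]2(C)O[C@H]2CC/C(C[Si](C)(C)C)=C/CC[C@H]3[C@]4(C)CCC(=O)C(C)(C)O[C@H]4CC[C@@]3(C)O | intermediate
26 | C10′ trimethylsilyl ether of 25 | CC1(C)O[C@H]1CC[C@]2(C)O[C@H]2CC/C(C[Si](C)(C)C)=C/CC[C@H]3[C@]4(C)CCC(=O)C(C)(C)O[C@H]4CC[C@@]3(C)O[Si](C)(C)C | intermediate
27 | bicyclic epoxonium triflate from 26 (O bonded to C2, C6 and C7; C3–OSiMe3) | CC1(C)[C@@H](O[Si](C)(C)C)CC[C@@]2(C)[C@H](CC/C(C[Si](C)(C)C)=C/CC[C@H]3[C@]4(C)CCC(=O)C(C)(C)O[C@H]4CC[C@@]3(C)O[Si](C)(C)C)[O+]12.[O-]S(=O)(=O)C(F)(F)F | intermediate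
28 | bis(trimethylsilyl) ether of the target | C=C1CC[C@@H]2OC(C)(C)[C@@H](O[Si](C)(C)C)CC[C@@]2(C)[C@@H]1CC[C@H]1[C@]2(C)CCC(=O)C(C)(C)O[C@H]2CC[C@@]1(C)O[Si](C)(C)C | intermediate
29 | CNP0160418.1 | C=C1CC[C@@H]2OC(C)(C)[C@@H](O)CC[C@@]2(C)[C@@H]1CC[C@H]1[C@]2(C)CCC(=O)C(C)(C)O[C@H]2CC[C@@]1(C)O | target

**Step count**

Total step count: 17. Longest linear sequence: 15 (steps 1–10 and 13–17).

**Steps most likely to fail**

**Step 16.**
- **Risk:** The silyl triflate may be diverted by the unprotected C3′ ketone (enol silane formation) and by the carbinol (release of triflic acid). Protodesilylation of the allylsilane, exo opening or a 1,2-hydride shift of an activated epoxide could then outrun the ordered cascade.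
- **Fallback:** It sets out from 24 and comes back at 29. It moves the C3′ oxidation behind the ring closure and differentiates the two secondary oxygens by their silyl groups.
- **Route:** 24 is silylated under neutral conditions with N-(trimethylsilyl)imidazole to the bis(trimethylsilyl) ether of the diol F1. The cyclisation is run at the alcohol oxidation level with TBSOTf/DTBMP in CH2Cl2 at −78 °C, so the new C3 oxygen emerges as the only tert-butyldimethylsilyl ether in the tetracyclic tris(silyl) ether F2. Citric acid in methanol removes only the trimethylsilyl groups and gives the C3-TBS diol F3. Dess–Martin oxidation gives the C3-TBS keto carbinol F4, and HF·pyridine then delivers 29.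

**Step 5.**
- **Risk:** The ester lowers the nucleophilicity of the allylsilane. The epoxonium ion may therefore collapse by hydride shift or triflate capture before the C6′–C11′ bond forms.
- **Fallback:** It sets out from 19 and comes back at 12. It runs the cyclisation at the alcohol oxidation level of C12′, where the allylsilane is not conjugated.
- **Route:** 19 is protected with TBDPSCl/imidazole as the allylic tert-butyldiphenylsilyl ether F5, whose bulky, weakly basic oxygen resists ionisation. TMSOTf/DTBMP at −78 °C should give the bicyclic bis(silyl) ether F6. TBAF then removes both silyl groups to give 12.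

**Step 13.**
- **Risk:** The polylithiated sulfone may aggregate and dissolve poorly. Its alkoxides may attack the silicon of the bromide and trigger 1,4-elimination to the diene, or they may be O-allylated.
- **Fallback:** It sets out from 18 and comes back at 24. It replaces the polyanion by the monoanion of a fully protected fragment.
- **Route:** 18 is converted with TMSOTf/2,6-lutidine into the bis(trimethylsilyl) ether sulfone F7. One equivalent of n-BuLi followed by 21 at −78 °C gives the coupled bis(trimethylsilyl) ether sulfone F8. Buffered sodium amalgam gives the bis(trimethylsilyl) ether of the diol F1, and K2CO3 in methanol releases 24.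

**Further compounds**

F1 | step 16 | bis(trimethylsilyl) ether of diol 24 | CC1(C)O[C@H]1CC[C@]2(C)O[C@H]2CC/C(C[Si](C)(C)C)=C/CC[C@H]3[C@]4(C)CC[C@H](O[Si](C)(C)C)C(C)(C)O[C@H]4CC[C@@]3(C)O[Si](C)(C)C
F2 | step 16 | tetracyclic tris(silyl) ether (C3–OTBS, C3′–OTMS, C10′–OTMS) | C=C1CC[C@@H]2OC(C)(C)[C@@H](O[Si](C)(C)C(C)(C)C)CC[C@@]2(C)[C@@H]1CC[C@H]1[C@]2(C)CC[C@H](O[Si](C)(C)C)C(C)(C)O[C@H]2CC[C@@]1(C)O[Si](C)(C)C
F3 | step 16 | C3-TBS diol (free C3′–OH and C10′–OH) | C=C1CC[C@@H]2OC(C)(C)[C@@H](O[Si](C)(C)C(C)(C)C)CC[C@@]2(C)[C@@H]1CC[C@H]1[C@]2(C)CC[C@H](O)C(C)(C)O[C@H]2CC[C@@]1(C)O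
F4 | step 16 | C3-TBS keto carbinol | C=C1CC[C@@H]2OC(C)(C)[C@@H](O[Si](C)(C)C(C)(C)C)CC[C@@]2(C)[C@@H]1CC[C@H]1[C@]2(C)CCC(=O)C(C)(C)O[C@H]2CC[C@@]1(C)O
F5 | step 5 | tert-butyldiphenylsilyl ether of 19 | CC1(C)O[C@H]1CC[C@]2(C)O[C@H]2CC/C(C[Si](C)(C)C)=C/CO[Si](c3ccccc3)(c4ccccc4)C(C)(C)C
F6 | step 5 | bicyclic bis(silyl) ether (C3′–OTMS, C12′–OTBDPS) | C=C1CC[C@@H]2OC(C)(C)[C@@H](O[Si](C)(C)C)CC[C@@]2(C)[C@@H]1CO[Si](c3ccccc3)(c4ccccc4)C(C)(C)C
F7 | step 13 | bis(trimethylsilyl) ether of sulfone 18 | C[C@@]1(O[Si](C)(C)C)CC[C@@H]2OC(C)(C)[C@@H](O[Si](C)(C)C)CC[C@@]2(C)[C@@H]1CS(=O)(=O)c3ccccc3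
F8 | step 13 | coupled bis(trimethylsilyl) ether sulfone (C12′ epimers) | CC1(C)O[C@H]1CC[C@]2(C)O[C@H]2CC/C(C[Si](C)(C)C)=C/CC([C@H]3[C@]4(C)CC[C@H](O[Si](C)(C)C)C(C)(C)O[C@H]4CC[C@@]3(C)O[Si](C)(C)C)S(=O)(=O)c5ccccc5
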